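**Retrosynthetic overview**
- The target comes from its heptabenzyl ether by one neutral global hydrogenolysis, which leaves C2 untouched.
- The flavanone pyranone ring (ring C) is closed last: the C2–O1 bond is made by a catalytic enantioselective 6-endo oxa-Michael cyclization of a 2'-hydroxychalcone, which sets the only stereocenter (S).
- The chalcone comes from a Claisen–Schmidt condensation of 2-hydroxy-4,6-bis(benzyloxy)acetophenone with a flavonyl-substituted benzaldehyde.
- The biaryl bond comes from a one-pot borylation/Suzuki coupling of 3,4-bis(benzyloxy)-5-bromobenzaldehyde with 8-iodo-tri-O-benzylapigenin.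
- Ring order: the three flavone rings arrive intact in apigenin, flavanone ring A arrives in phloroacetophenone, and flavanone ring C is the only ring built.

**Assumption:** the target SMILES carries no axial descriptor, so the tri-ortho-substituted biaryl axis is treated as not configurationally fixed; the only stereocenter is C2 of the flavanone, which is S.

**Catalyst A (step 7):** the bifunctional iminophosphorane–thiourea made by Staudinger reaction of tris(4-methoxyphenyl)phosphine with the azide of the tert-leucine-derived 3,5-bis(trifluoromethyl)phenyl thiourea. SMILES (configuration not encoded): COc1ccc(cc1)P(=NCC(NC(=S)Nc1cc(cc(c1)C(F)(F)F)C(F)(F)F)C(C)(C)C)(c1ccc(OC)cc1)c1ccc(OC)cc1. Which antipode of A gives the 2S product cannot be predicted with confidence; it is fixed in a first screen on 10 (chiral HPLC plus the circular dichroism sign of the flavanone). Both antipodes are made the same way from L- or D-tert-leucine.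

**Route**

Step 1
Reactants: 1 apigenin (5,7-dihydroxy-2-(4-hydroxyphenyl)-4H-chromen-4-one)
Product: 2 5,7-bis(benzyloxy)-2-[4-(benzyloxy)phenyl]-4H-chromen-4-one (tri-O-benzylapigenin)
Conditions: BnBr (4.5 equiv), K2CO3, DMF, 80 °C, 16 h
Reagents that add atoms: benzyl bromide, BrCc1ccccc1
Why: Williamson ether synthesis; heat and excess bromide are needed only for the hydrogen-bonded 5-OH, which must be capped because a free 5-OH would steer the later iodination to C6.

Step 2
Reactants: 2 tri-O-benzylapigenin
Product: 3 5,7-bis(benzyloxy)-2-[4-(benzyloxy)phenyl]-8-iodo-4H-chromen-4-one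
Conditions: NIS (1.1 equiv), TFA (cat.), MeCN–CH2Cl2, 0 °C → rt
Reagents that add atoms: N-iodosuccinimide, O=C1CCC(=O)N1I
Why: electrophilic aromatic iodination (SEAr); in fully O-alkylated 5,7-dioxygenated flavones the phloroglucinol-type ring A is the most electron-rich ring and reacts at C8 rather than at C6, which is flanked by two benzyloxy groups, as is known for the trimethyl ether.

Step 3
Reactants: 4 3-bromo-4,5-dihydroxybenzaldehyde
Product: 5 3,4-bis(benzyloxy)-5-bromobenzaldehyde
Conditions: BnBr (2.4 equiv), K2CO3, DMF, 60 °C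
Reagents that add atoms: benzyl bromide, BrCc1ccccc1
Why: Williamson ether synthesis of both catechol hydroxyls; the aldehyde and the aryl bromide are inert to these conditions.

Step 4
Reactants: 5 3,4-bis(benzyloxy)-5-bromobenzaldehyde (1.2 equiv); 3 8-iodo-tri-O-benzylapigenin
Product: 7 3,4-bis(benzyloxy)-5-{5,7-bis(benzyloxy)-2-[4-(benzyloxy)phenyl]-4-oxo-4H-chromen-8-yl}benzaldehyde, via aryl pinacol boronate 6 (not isolated)
Conditions: B2pin2 (1.05 equiv to 5), KOAc, PdCl2(dppf) (3 mol%), dioxane, 90 °C; then 3, Pd(OAc)2/SPhos (5/10 mol%), aq K3PO4, 90 °C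
Reagents that add atoms: bis(pinacolato)diboron, CC1(C)OB(OC1(C)C)B1OC(C)(C)C(C)(C)O1 (its boryl group is carried by intermediate 6 only and is lost in the coupling)
Why: Miyaura borylation followed by Suzuki–Miyaura coupling in one pot; boron sits on the less hindered ring and the di-ortho-substituted iodide 3 is the electrophile, an arrangement that SPhos-ligated palladium handles for tri-ortho-substituted biaryls, and no stereocenter is present yet that base could harm.

Step 5
Reactants: 8 2,4,6-trihydroxyacetophenone (phloroacetophenone)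
Product: 9 1-[2,4-bis(benzyloxy)-6-hydroxyphenyl]ethan-1-one
Conditions: BnBr (2.05 equiv), K2CO3, DMF, 0 °C → rt
Reagents that add atoms: benzyl bromide, BrCc1ccccc1
Why: Williamson ether synthesis; selective because one ortho hydroxyl stays locked in a hydrogen bond to the ketone and is the least nucleophilic, and the two ortho hydroxyls are equivalent so a single dibenzyl ether results.

Step 6
Reactants: 9 1-[2,4-bis(benzyloxy)-6-hydroxyphenyl]ethan-1-one; 7 biaryl aldehyde
Product: 10 (2E)-1-[2,4-bis(benzyloxy)-6-hydroxyphenyl]-3-(3,4-bis(benzyloxy)-5-{5,7-bis(benzyloxy)-2-[4-(benzyloxy)phenyl]-4-oxo-4H-chromen-8-yl}phenyl)prop-2-en-1-one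
Conditions: KOH (50% aq), EtOH–THF, rt, 24 h; then 1 M HCl, 0 °C
Reagents that add atoms: none
Why: Claisen–Schmidt (crossed aldol) condensation; 7 has no α-hydrogen, dehydration gives the conjugated E-enone, and in strong base the product rests as the ring-open phenoxide so no racemic flavanone forms before the cold acidification.

Step 7
Reactants: 10 2'-hydroxychalcone
Product: 11 (2S)-5,7-bis(benzyloxy)-2-(3,4-bis(benzyloxy)-5-{5,7-bis(benzyloxy)-2-[4-(benzyloxy)phenyl]-4-oxo-4H-chromen-8-yl}phenyl)-2,3-dihydro-4H-chromen-4-one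
Conditions: catalyst A (10 mol%, antipode giving 2S), toluene, –20 °C, 24–48 h; then AcOH (cat.), filtration through SiO2
Reagents that add atoms: none
Why: Proposed new method: an enantioselective 6-endo-trig intramolecular oxa-Michael addition of a non-activated 2'-hydroxychalcone under bifunctional iminophosphorane–thiourea catalysis, in which the superbasic iminophosphorane deprotonates the chelated 2'-OH to a tight chiral phenoxide/iminophosphonium ion pair while the thiourea N–H pair binds the enone carbonyl, so the phenoxide adds to one face of the enone and the enolate is protonated by the iminophosphonium, forming the C2–O1 bond and setting C2 as S under kinetic control (the 6'-benzyloxy group destabilises the planar chalcone, so the closed form is favoured and the retro-reaction is slow at –20 °C, and the base-neutral flavone unit cannot sequester the catalyst as it would a chiral acid); the closest known reaction types are the iminophosphorane-catalysed oxa-Michael addition of alcohols to unsaturated esters and amides and the cinchona–thiourea cyclization of ester-activated 2'-hydroxychalcones, neither of which has been shown on a plain chalcone such as 10.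

Step 8
Reactants: 11 (2S)-flavanone heptabenzyl ether
Product: 12 (2S)-2-{3,4-dihydroxy-5-[5,7-dihydroxy-2-(4-hydroxyphenyl)-4-oxo-4H-chromen-8-yl]phenyl}-5,7-dihydroxy-2,3-dihydro-4H-chromen-4-one (CNP0204144.1)
Conditions: H2 (1 atm), Pd/C (10 wt% Pd on carbon), THF–MeOH, rt
Reagents that add atoms: none
Why: catalytic hydrogenolysis of the seven benzyl ethers under neutral conditions; no base or strong acid reaches the C2 stereocenter, and the flavone C2=C3 bond and the flavanone ketone are reduced much more slowly than O-benzyl groups are cleaved.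

**Compound list**

1 | apigenin | O=c1cc(-c2ccc(O)cc2)oc2cc(O)cc(O)c12 | starting material
2 | 5,7-bis(benzyloxy)-2-[4-(benzyloxy)phenyl]-4H-chromen-4-one | O=c1cc(-c2ccc(OCc3ccccc3)cc2)oc2cc(OCc3ccccc3)cc(OCc3ccccc3)c12 | intermediate
3 | 5,7-bis(benzyloxy)-2-[4-(benzyloxy)phenyl]-8-iodo-4H-chromen-4-one | O=c1cc(-c2ccc(OCc3ccccc3)cc2)oc2c(I)c(OCc3ccccc3)cc(OCc3ccccc3)c12 | intermediate
4 | 3-bromo-4,5-dihydroxybenzaldehyde | O=Cc1cc(O)c(O)c(Br)c1 | starting material
5 | 3,4-bis(benzyloxy)-5-bromobenzaldehyde | O=Cc1cc(OCc2ccccc2)c(OCc2ccccc2)c(Br)c1 | intermediate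
6 | 3,4-bis(benzyloxy)-5-(4,4,5,5-tetramethyl-1,3,2-dioxaborolan-2-yl)benzaldehyde | O=Cc1cc(OCc2ccccc2)c(OCc2ccccc2)c(B2OC(C)(C)C(C)(C)O2)c1 | intermediate (not isolated)
7 | 3,4-bis(benzyloxy)-5-{5,7-bis(benzyloxy)-2-[4-(benzyloxy)phenyl]-4-oxo-4H-chromen-8-yl}benzaldehyde | O=Cc1cc(OCc2ccccc2)c(OCc2ccccc2)c(-c2c(OCc3ccccc3)cc(OCc3ccccc3)c3c(=O)cc(-c4ccc(OCc5ccccc5)cc4)oc23)c1 | intermediate
8 | 2,4,6-trihydroxyacetophenone | CC(=O)c1c(O)cc(O)cc1O | starting material
9 | 1-[2,4-bis(benzyloxy)-6-hydroxyphenyl]ethan-1-one | CC(=O)c1c(O)cc(OCc2ccccc2)cc1OCc1ccccc1 | intermediate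
10 | (2E)-1-[2,4-bis(benzyloxy)-6-hydroxyphenyl]-3-(3,4-bis(benzyloxy)-5-{5,7-bis(benzyloxy)-2-[4-(benzyloxy)phenyl]-4-oxo-4H-chromen-8-yl}phenyl)prop-2-en-1-one | O=C(/C=C/c1cc(OCc2ccccc2)c(OCc2ccccc2)c(-c2c(OCc3ccccc3)cc(OCc3ccccc3)c3c(=O)cc(-c4ccc(OCc5ccccc5)cc4)oc23)c1)c1c(O)cc(OCc2ccccc2)cc1OCc1ccccc1 | intermediate
11 | (2S)-5,7-bis(benzyloxy)-2-(3,4-bis(benzyloxy)-5-{5,7-bis(benzyloxy)-2-[4-(benzyloxy)phenyl]-4-oxo-4H-chromen-8-yl}phenyl)-2,3-dihydro-4H-chromen-4-one | O=C1C[C@@H](c2cc(OCc3ccccc3)c(OCc3ccccc3)c(-c3c(OCc4ccccc4)cc(OCc4ccccc4)c4c(=O)cc(-c5ccc(OCc6ccccc6)cc5)oc34)c2)Oc2cc(OCc3ccccc3)cc(OCc3ccccc3)c21 | intermediate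
12 | (2S)-2-{3,4-dihydroxy-5-[5,7-dihydroxy-2-(4-hydroxyphenyl)-4-oxo-4H-chromen-8-yl]phenyl}-5,7-dihydroxy-2,3-dihydro-4H-chromen-4-one (CNP0204144.1) | O=C1C[C@@H](c2cc(O)c(O)c(-c3c(O)cc(O)c4c(=O)cc(-c5ccc(O)cc5)oc34)c2)Oc2cc(O)cc(O)c21 | target

**Step count**

Total steps: 8. Longest linear sequence: 6 (steps 1, 2, 4, 6, 7, 8, from apigenin 1 to target 12).

**Three steps most likely to fail**

Step 7, the proposed new cyclization, is the least certain step. A plain chalcone is a weak acceptor, the selectivity of catalyst A on it is untested, the superbase could erode the ee of 11 by retro-oxa-Michael opening, and the chalcone/flavanone equilibrium may cap conversion. The fallback uses only known chemistry and sets out from 10. Heating 10 with NaOAc in EtOH–THF at reflux (the standard thermodynamic chalcone–flavanone isomerisation) gives the racemic flavanone heptabenzyl ether F1. Preparative chiral SFC on an amylose tris(3,5-dimethylphenylcarbamate) phase then separates 11 from the (2R)-flavanone heptabenzyl ether F2. F2 is returned to F1 by brief warming with DBU in toluene (ring opening to 10 and re-closure) and resolved again. The fallback comes back to the route at 11.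

Step 4, the one-pot borylation/Suzuki coupling, may suffer protodeboronation of 6, slow coupling at the di-ortho-substituted C8 of 3, and homocoupling from residual diboron. The fallback changes the organometallic partner to tin and removes the base. It sets out from 5, which with (Me3Sn)2 and Pd(PPh3)4 in toluene at 100 °C gives 3,4-bis(benzyloxy)-5-(trimethylstannyl)benzaldehyde F3. Copper-assisted Stille coupling of this stannane with 3 (Pd(PPh3)4, CuI, CsF, DMF, 45 °C) then gives the biaryl, and the fallback comes back to the route at 7.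

Step 8, the sevenfold hydrogenolysis, may reduce the flavone C2=C3 bond, cleave the benzylic C2–O1 bond of the flavanone, or stall at partly benzylated, poorly soluble intermediates. The fallback replaces reductive cleavage by Lewis-acid debenzylation with a cation scavenger. It sets out from 11, which is treated with excess BCl3 and pentamethylbenzene in CH2Cl2 at –78 °C and then quenched with MeOH. No hydrogen or metal is present, so neither over-reduction nor ring hydrogenolysis can occur, and the low temperature protects C2. It makes no new compound (F0) and comes back to the route at 12.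

**Further compounds**

F1 | step 7 | racemic 5,7-bis(benzyloxy)-2-(3,4-bis(benzyloxy)-5-{5,7-bis(benzyloxy)-2-[4-(benzyloxy)phenyl]-4-oxo-4H-chromen-8-yl}phenyl)-2,3-dihydro-4H-chromen-4-one (racemate, no stereodescriptor) | O=C1CC(c2cc(OCc3ccccc3)c(OCc3ccccc3)c(-c3c(OCc4ccccc4)cc(OCc4ccccc4)c4c(=O)cc(-c5ccc(OCc6ccccc6)cc5)oc34)c2)Oc2cc(OCc3ccccc3)cc(OCc3ccccc3)c21
F2 | step 7 | (2R)-5,7-bis(benzyloxy)-2-(3,4-bis(benzyloxy)-5-{5,7-bis(benzyloxy)-2-[4-(benzyloxy)phenyl]-4-oxo-4H-chromen-8-yl}phenyl)-2,3-dihydro-4H-chromen-4-one | O=C1C[C@H](c2cc(OCc3ccccc3)c(OCc3ccccc3)c(-c3c(OCc4ccccc4)cc(OCc4ccccc4)c4c(=O)cc(-c5ccc(OCc6ccccc6)cc5)oc34)c2)Oc2cc(OCc3ccccc3)cc(OCc3ccccc3)c21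
F3 | step 4 | 3,4-bis(benzyloxy)-5-(trimethylstannyl)benzaldehyde | O=Cc1cc(OCc2ccccc2)c(OCc2ccccc2)c([Sn](C)(C)C)c1
F0 | step 8 | none | none
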